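## Analysis of the target

Penithochromone T (12) is a 5-hydroxy-7-methoxychromone. Ring A is the benzene ring C4a–C5–C6–C7–C8–C8a and ring B is the γ-pyrone O1–C2–C3–C4–C4a–C8a. C2 carries an unbranched chain C1′–C9′: C1′H2, carbinol C2′, four methylenes C3′–C6′, and the (E)-enoic acid C7′=C8′–C9′O2H.

C2′ is the only stereocentre, and the SMILES string reads as (R) (OH > C1′ > C3′ > H). It is isolated, so nothing in the molecule can relay its configuration; it has to be resolved, bought or set by a catalyst.

The weak spot is the segment C2–C1′–C2′. C1′–H is vinylogously acidic through C2=C3–C4=O, so the C2′ hydroxy group behaves like the β-hydroxy group of a masked 1,3-diketone. It is open to E1cB dehydration and retro-aldol cleavage in strong base, and to dehydration in hot acid.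

Ring B is opened at C2 by hydroxide and other hard nucleophiles. The enoic acid is a Michael acceptor. The 5-OH is chelated to C4=O.

The oxygen functions at C2′ and C9′ are 1,8-related (dissonant), so ordinary polar bond formations alone cannot link them.

The route is built on two features of rings A and B:
- C4a lies between two oxygen-bearing carbons (C5 and C8a) and para to C7–OMe. While ring B is open, ring A therefore has a mirror plane through C4a and C7, and O1 and the 5-OH are the same kind of oxygen.
- The three ring B carbons outside ring A are a one-carbon carbonyl unit (C4) next to a two-carbon unit at the alkyne oxidation level (C3, C2).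

The difficulty is not size. It is to be brief, to use no protecting groups for three hydroxy groups and an acid, and never to expose the β-hydroxyalkyl pyrone to the strong bases and hot acids of the classical chromone syntheses.

## Retrosynthetic reasoning

**C7′=C8′ (12 ⇒ 10 + 11).** The alkene is cut by cross metathesis into the terminal olefin 10 and acrylic acid 11. A non-polar bond formation removes the dissonant C2′/C9′ relationship without any polarity reversal. The acid also arrives free, so no ester has to be hydrolysed next to a base-sensitive pyrone. Placing this step last keeps the Michael acceptor away from the acetylide, the amine and the palladium of the earlier steps. The forward reaction must be E-selective and must tolerate a phenol, an alcohol and an acid.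

**Ring B (10 ⇒ 2 + 6 + 7).** Three bonds are cut at once: C4a–C4, C4–C3 and O1–C2. This leaves iodoresorcinol 2, carbon monoxide 7 as C4, and the unprotected alkynol 6, whose two alkyne carbons are C3 and C2. All fragments are then far simpler than 10. The mirror plane of 2 makes the choice of the closing oxygen irrelevant, so the 5-OH needs no protection and no later unmasking. The forward reaction has to take up 7 before the alkyne couples, giving alkynone 8. It then has to close the six-membered and not the five-membered ring, which the amine adduct 9 secures. The medium is never more basic than a secondary amine, which is what the C2–C1′–C2′ segment needs.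

**C2–C1′ (6 ⇒ 4 + 5).** In the target C2 is an acceptor carbon, and C1′ in epoxide 4 is an acceptor as well. The bond becomes possible because C2 is brought in with reversed polarity, as the carbanion of acetylide 5. Attack at the unsubstituted epoxide carbon forms C2–C1′, frees the C2′ oxygen and leaves the stereocentre untouched. An aldol-type C1′–C2′ cut would have to create the stereocentre; this cut only has to preserve it.

**The stereocentre (4 ⇒ 3).** Epoxide 4 is the slow-reacting enantiomer in the hydrolytic kinetic resolution of commercial racemic 3. Half of a cheap C8 building block is given up in the first step of the sequence, in exchange for dependable enantiomeric purity and one single operation.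

**C4a–I (2 ⇒ 1).** Iodide 2 comes from 5-methoxyresorcinol 1 by electrophilic iodination between the two hydroxy groups. Ring A itself is not cut. Compound 1 already holds the C5/C7/C8a oxygen pattern and the O-methyl differentiation, so a de novo benzannulation would cost more steps than it could win.

## Alternatives that were turned down

**Alternative 1:** the textbook cut, C2–C3 and then O1–C2.
- Forward: the polyanion of 2,6-dihydroxy-4-methoxyacetophenone A1 (or its O-acyl form in the Baker–Venkataraman variant) is acylated with methyl (R)-3-(tert-butyldimethylsilyloxy)non-8-enoate A2. This gives the 1,3-diketone A3, which acid cyclodehydrates and desilylates to 10.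
- Turned down: A2 is an enolisable ester with a β-oxygen, so the three or more equivalents of strong base that A1 needs invite E1cB loss of the silyloxy group.
- A2 also needs its own asymmetric synthesis (acetate aldol, or β-keto ester hydrogenation that endangers the terminal alkene) plus a protection step.
- The closing acid step heats exactly the β-oxygenated pyrone that dehydrates most easily.
- The sequence would be about twice as long as the chosen one and would carry protecting groups throughout.

**Alternative 2:** the shortest cut on paper, C1′–C2′.
- Forward: 5-hydroxy-7-methoxy-2-methylchromone A4 is doubly deprotonated, and the vinylogous enolate is added to hept-6-enal A5 to give carbinol A6.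
- Turned down: an achiral lithium dienolate and an achiral aldehyde create the only stereocentre without control, so A6 is racemic. The reaction type offers no close catalytic asymmetric version for 2-methylchromones.
- Repair by oxidation to ketone A7 and asymmetric reduction adds two steps. A7 is an enolised vinylogous tricarbonyl compound whose reduction has no clear facial bias.
- The lithium aldolate is also set up for retro-aldol cleavage and E1cB elimination.

**Alternative 3:** a ring switch that cuts C4–C4a and O1–C2 and carries C4–C3–C2–C1′–C2′ as a lactone.
- Forward: a catalytic asymmetric hetero-Diels–Alder reaction of A5 with a 1,3-dioxygenated silyl ketene acetal diene gives (R)-6-(hex-5-en-1-yl)-4-methoxy-5,6-dihydro-2H-pyran-2-one A8.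
- The aryllithium A9 then adds to the lactone carbonyl. Acid removes the acetals, closes ring B by displacement of the methoxy group and frees the C2′–OH.
- Turned down: A9 is hindered on both sides and strongly basic, while A8 has acidic γ-protons whose removal opens the lactone to a dienoate.
- The acid step ionises the intermediate lactol and passes through dihydropyranone A10. There the C2′–O bond is that of a vinylogous carboxylate leaving group β to a ketone, so retro-oxa-Michael opening threatens both racemisation and elimination.
- Two acetal groups must be put on and taken off, and such cycloadditions are least selective with unbranched aliphatic aldehydes.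

Key step: step 4

Remark on the chemistry: the sense of the resolution in step 2 is assigned by analogy with other unbranched 1-alkyloxiranes, whose (S)-enantiomer is hydrolysed faster by the (R,R)-catalyst.

## Route

Step 1
Reactants: 1 5-methoxyresorcinol (5-methoxybenzene-1,3-diol)
Product: 2 2-iodo-5-methoxybenzene-1,3-diol
Conditions: I2 (1.0 equiv), NaHCO3 (1.1 equiv), H2O, 0 °C to rt
Reagents that add atoms: iodine, II
Why: Electrophilic aromatic iodination under the aqueous bicarbonate conditions that convert resorcinols into 2-iodoresorcinols; the position between the two hydroxy groups is ortho to both phenol(ate) oxygens, para to the methoxy group and the least hindered of the three activated sites. One equivalent of iodine at low temperature should hold back multiple iodination.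

Step 2
Reactants: 3 rac-2-(hex-5-en-1-yl)oxirane (1,2-epoxy-7-octene)
Product: 4 (R)-2-(hex-5-en-1-yl)oxirane
Conditions: (R,R)-[N,N′-bis(3,5-di-tert-butylsalicylidene)-1,2-cyclohexanediaminato]Co(OAc) (0.5 mol %), H2O (0.55 equiv), neat, 0 °C to rt, then distillation
Reagents that add atoms: none
Why: Hydrolytic kinetic resolution of a terminal epoxide with a chiral trivalent cobalt salen complex; the (S)-enantiomer is hydrolysed to the diol, and at slightly more than half conversion the unreacted (R)-epoxide should be left in high enantiomeric purity and is separated by distillation. This step fixes the C2′ configuration of the target.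

Step 3
Reactants: 4 (R)-2-(hex-5-en-1-yl)oxirane; 5 lithium acetylide–ethylenediamine complex
Product: 6 (R)-dec-9-en-1-yn-4-ol
Conditions: 5 (1.5 equiv), DMSO, 15 °C to rt; then H2O
Reagents that add atoms: none
Why: Nucleophilic opening of a terminal epoxide by an acetylide at the unsubstituted carbon, a standard route to homopropargylic alcohols. No bond to the stereocentre is made or broken, so (R)-4 gives (R)-6, and the remote terminal alkene is inert.

Step 4
Reactants: 2 2-iodo-5-methoxybenzene-1,3-diol; 6 (R)-dec-9-en-1-yn-4-ol; 7 carbon monoxide
Product: 10 (R)-5-hydroxy-2-(2-hydroxyoct-7-en-1-yl)-7-methoxy-4H-chromen-4-one, via alkynone 8 (not isolated), via enaminone 9 (not isolated)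
Conditions: PdCl2(dppf) (3 mol %), CO (10 bar), Et2NH, 90 °C
Reagents that add atoms: diethylamine, CCNCC (its atoms stand in 9 only)
Why: Zerovalent palladium formed in situ inserts into the C–I bond of 2, 7 migrates into the electron-rich aryl–palladium bond, and amine-assisted alkynylation with 6 followed by reductive elimination forms C4a–C4 and C4–C3 in alkynone 8. Diethylamine adds to the β-carbon of 8 (the future C2) to give enaminone 9, and one ortho hydroxy group displaces the amine by addition–elimination, which forms O1–C2. The closest known reaction type is the palladium-catalysed carbonylative annulation of o-iodophenols with terminal alkynes in a secondary amine (carbonylative Sonogashira coupling and oxa-Michael ring closure). Ring B closes in the 6-endo mode (6-endo-trig on 9, formally 6-endo-dig on 8), and the 5-exo closure to an aurone is shut off because only the β-carbon of 9 is electrophilic. No stereocentre is formed: C2′ takes part in no bond change and meets nothing more basic than the amine, so the (R) configuration of 6 is carried over. No selectivity between the two phenols is needed, because they are equivalent in 2, 8 and 9, so either closure gives 10 and the other oxygen becomes the chelated 5-OH. Uptake of 7 has to outrun direct alkynylation, which would end in a benzofuran, and the copper-free medium, the CO pressure and the fast migration of a donor-rich aryl group secure this. The terminal alkene and the secondary alcohol of 6 are much poorer partners for the aroylpalladium species than the alkyne C–H and amine pair and should stay untouched.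

Step 5
Reactants: 10 (R)-5-hydroxy-2-(2-hydroxyoct-7-en-1-yl)-7-methoxy-4H-chromen-4-one; 11 acrylic acid
Product: 12 penithochromone T, (R,E)-8-hydroxy-9-(5-hydroxy-7-methoxy-4-oxo-4H-chromen-2-yl)non-2-enoic acid
Conditions: 11 (4 equiv), second-generation Hoveyda–Grubbs catalyst (H2IMes)Cl2Ru(=CH-C6H4-2-OiPr) (5 mol %), CH2Cl2, 40 °C
Reagents that add atoms: none
Why: Olefin cross metathesis between a rapidly homodimerising terminal alkene and an electron-poor acrylic partner, a pairing that is inherently cross-selective and gives the (E)-enoic acid under thermodynamic control. The trisubstituted, electron-poor C2=C3 bond of ring B does not take part, and phenol, alcohol and acid are tolerated by the ruthenium carbene.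

## Compound list

1 | 5-methoxyresorcinol (5-methoxybenzene-1,3-diol) | COc1cc(O)cc(O)c1 | starting material
2 | 2-iodo-5-methoxybenzene-1,3-diol | COc1cc(O)c(I)c(O)c1 | intermediate
3 | rac-2-(hex-5-en-1-yl)oxirane | C=CCCCCC1CO1 | starting material
4 | (R)-2-(hex-5-en-1-yl)oxirane | C=CCCCC[C@@H]1CO1 | intermediate
5 | lithium acetylide–ethylenediamine complex | [Li+].[C-]#C.NCCN | starting material
6 | (R)-dec-9-en-1-yn-4-ol | C#CC[C@H](O)CCCCC=C | intermediate
7 | carbon monoxide | [C-]#[O+] | starting material
8 | (R)-1-(2,6-dihydroxy-4-methoxyphenyl)-5-hydroxyundec-10-en-2-yn-1-one | COc1cc(O)c(C(=O)C#CC[C@H](O)CCCCC=C)c(O)c1 | intermediate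
9 | (R,E)-3-(diethylamino)-1-(2,6-dihydroxy-4-methoxyphenyl)-5-hydroxyundeca-2,10-dien-1-one | COc1cc(O)c(C(=O)/C=C(/N(CC)CC)C[C@H](O)CCCCC=C)c(O)c1 | intermediate
10 | (R)-5-hydroxy-2-(2-hydroxyoct-7-en-1-yl)-7-methoxy-4H-chromen-4-one | COc1cc(O)c2c(=O)cc(C[C@H](O)CCCCC=C)oc2c1 | intermediate
11 | acrylic acid | C=CC(=O)O | starting material
12 | penithochromone T, (R,E)-8-hydroxy-9-(5-hydroxy-7-methoxy-4-oxo-4H-chromen-2-yl)non-2-enoic acid | COc1cc(O)c2c(=O)cc(C[C@H](O)CCCC/C=C/C(=O)O)oc2c1 | target

## Step count and least certain steps

Total step count: 5. Longest linear sequence: 4 (steps 2, 3, 4 and 5). No protecting group is used.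

**Step 4 (key step).**
- The most likely failure is interception of the aroylpalladium species before the alkynyl group is transferred. The amine solvent could do this (aminocarbonylation), or a phenol of a second molecule, because the two ortho hydroxy groups crowd the metal.
- Direct alkynylation without uptake of 7, followed by 5-endo closure, is a further drain.
- Reductive loss of iodine from the very electron-rich ring is another.
- The fallback changes the disconnection to C2–C3. It sets out from 4 and comes back to the route at 10.
- Ring-expanding carbonylation of 4 with 7 ([(salph)Al(THF)2][Co(CO)4], THF, 50 °C) inserts the carbonyl group into the unsubstituted C–O bond. It gives, with the stereocentre untouched, (R)-4-(hex-5-en-1-yl)oxetan-2-one F1.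
- The lithium polyanion of commercial A1 (LiN(SiMe3)2, THF, −78 °C) opens F1 at the acyl carbon. The product is (R)-1-(2,6-dihydroxy-4-methoxyphenyl)-5-hydroxyundec-10-ene-1,3-dione F2, in which the carbinol oxygen is released as an alkoxide and never needs protection.
- Mild acid (AcOH, catalytic HCl, rt to 40 °C) cyclodehydrates F2 to 10.

**Step 1.**
- All three free ring positions are activated by three oxygens. Iodination next to the methoxy group and multiple iodination are therefore the likely problems.
- The product can also lose iodine again by protodeiodination on an acidic work-up.
- The fallback replaces electrophilic substitution by directed ortho-metalation. It sets out from 1 and comes back at 2.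
- Compound 1 is converted (MOMCl, iPr2NEt, CH2Cl2) into 1-methoxy-3,5-bis(methoxymethoxy)benzene F3.
- F3 is lithiated between the two chelating acetal groups (n-BuLi, THF, 0 °C) and quenched with I2 to give 2-iodo-5-methoxy-1,3-bis(methoxymethoxy)benzene F4.
- F4 is deprotected with catalytic HCl in MeOH at 40 °C to give 2.

**Step 5.**
- Decay of the ruthenium carbene in the presence of the chelating 5-hydroxy-4-oxo unit and the free acid can release hydride species. These move the terminal double bond along the chain before metathesis and so shorten the chain.
- Homodimerisation of 10 is the second drain.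
- The fallback replaces metathesis by carbonyl olefination. It sets out from 10 and comes back at 12.
- Lemieux–Johnson cleavage (OsO4 catalytic, NaIO4, 2,6-lutidine, dioxane/H2O) of the terminal alkene gives (R)-6-hydroxy-7-(5-hydroxy-7-methoxy-4-oxo-4H-chromen-2-yl)heptanal F5.
- Wittig reaction with Ph3P=CHCO2tBu (CH2Cl2, rt) gives tert-butyl (R,E)-8-hydroxy-9-(5-hydroxy-7-methoxy-4-oxo-4H-chromen-2-yl)non-2-enoate F6.
- CF3CO2H in CH2Cl2 at 0 °C cleaves the ester of F6 to give 12.

## Further compounds

F1 | step 4 | (R)-4-(hex-5-en-1-yl)oxetan-2-one | O=C1C[C@@H](CCCCC=C)O1
F2 | step 4 | (R)-1-(2,6-dihydroxy-4-methoxyphenyl)-5-hydroxyundec-10-ene-1,3-dione | COc1cc(O)c(C(=O)CC(=O)C[C@H](O)CCCCC=C)c(O)c1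
F3 | step 1 | 1-methoxy-3,5-bis(methoxymethoxy)benzene | COCOc1cc(OC)cc(OCOC)c1
F4 | step 1 | 2-iodo-5-methoxy-1,3-bis(methoxymethoxy)benzene | COCOc1cc(OC)cc(OCOC)c1I
F5 | step 5 | (R)-6-hydroxy-7-(5-hydroxy-7-methoxy-4-oxo-4H-chromen-2-yl)heptanal | COc1cc(O)c2c(=O)cc(C[C@H](O)CCCCC=O)oc2c1
F6 | step 5 | tert-butyl (R,E)-8-hydroxy-9-(5-hydroxy-7-methoxy-4-oxo-4H-chromen-2-yl)non-2-enoate | COc1cc(O)c2c(=O)cc(C[C@H](O)CCCC/C=C/C(=O)OC(C)(C)C)oc2c1
A1 | alternative 1 | 2,6-dihydroxy-4-methoxyacetophenone | CC(=O)c1c(O)cc(OC)cc1O
A2 | alternative 1 | methyl (R)-3-(tert-butyldimethylsilyloxy)non-8-enoate | COC(=O)C[C@H](O[Si](C)(C)C(C)(C)C)CCCCC=C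
A3 | alternative 1 | (R)-5-(tert-butyldimethylsilyloxy)-1-(2,6-dihydroxy-4-methoxyphenyl)undec-10-ene-1,3-dione | COc1cc(O)c(C(=O)CC(=O)C[C@H](O[Si](C)(C)C(C)(C)C)CCCCC=C)c(O)c1
A4 | alternative 2 | 5-hydroxy-7-methoxy-2-methyl-4H-chromen-4-one | Cc1cc(=O)c2c(O)cc(OC)cc2o1
A5 | alternative 2 | hept-6-enal | C=CCCCCC=O
A6 | alternative 2 | rac-5-hydroxy-2-(2-hydroxyoct-7-en-1-yl)-7-methoxy-4H-chromen-4-one | COc1cc(O)c2c(=O)cc(CC(O)CCCCC=C)oc2c1
A7 | alternative 2 | 5-hydroxy-7-methoxy-2-(2-oxooct-7-en-1-yl)-4H-chromen-4-one | COc1cc(O)c2c(=O)cc(CC(=O)CCCCC=C)oc2c1
A8 | alternative 3 | (R)-6-(hex-5-en-1-yl)-4-methoxy-5,6-dihydro-2H-pyran-2-one | COC1=CC(=O)O[C@H](CCCCC=C)C1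
A9 | alternative 3 | [4-methoxy-2,6-bis(methoxymethoxy)phenyl]lithium | [Li]c1c(OCOC)cc(OC)cc1OCOC
A10 | alternative 3 | (R)-6-(2,6-dihydroxy-4-methoxyphenyl)-2-(hex-5-en-1-yl)-2,3-dihydro-4H-pyran-4-one | COc1cc(O)c(C2=CC(=O)C[C@@H](CCCCC=C)O2)c(O)c1
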